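**Retrosynthetic overview**
- Target ⇐ one global hydrogenolysis of the tri-O-benzyl flavone: the 5-, 7- and 2'-OH are carried as benzyl ethers, the three OMe groups are in place from the start.
- Ring C (the only ring formed) ⇐ I2/DMSO oxidative cyclisation of a 2'-hydroxychalcone. Its single free ortho-OH sits next to the methoxy carbon, so closure can only give the 8-methoxy (not the 6-methoxy) flavone.
- Chalcone ⇐ Claisen–Schmidt condensation of a ring A acetophenone with a ring B benzaldehyde.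
- Ring A acetophenone ⇐ commercial 2',4'-bis(benzyloxy)-6'-hydroxyacetophenone by bromination ortho to the OH, then copper-catalysed Br→OMe exchange.
- Ring B aldehyde ⇐ commercial 2-hydroxy-4,5-dimethoxybenzaldehyde by O-benzylation.

Assumption: the target has no stereocentre and is achiral, so "single enantiomer" needs no stereocontrol; compounds 1 and 4 are taken as catalogue chemicals.

**Step 1**
Reactants: 1 1-[2,4-bis(benzyloxy)-6-hydroxyphenyl]ethan-1-one
Product: 2 1-[4,6-bis(benzyloxy)-3-bromo-2-hydroxyphenyl]ethan-1-one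
Conditions: NBS (1.0 equiv), MeCN, 0 °C to rt, dark
Reagents that add atoms: N-bromosuccinimide, O=C1CCC(=O)N1Br
Why: Electrophilic aromatic bromination goes to C3, which is ortho to the hydrogen-bonded OH and flanked by only one benzyloxy group, whereas C5 lies between two benzyloxy groups; this is the selectivity known for the dimethyl ether analogue.

**Step 2**
Reactants: 2 1-[4,6-bis(benzyloxy)-3-bromo-2-hydroxyphenyl]ethan-1-one
Product: 3 1-[4,6-bis(benzyloxy)-2-hydroxy-3-methoxyphenyl]ethan-1-one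
Conditions: NaOMe (6 equiv, 25% in MeOH), CuBr (0.2 equiv), DMF, 110 °C; then aq. HCl
Reagents that add atoms: sodium methoxide, [Na+].[O-]C
Why: Ullmann-type copper-catalysed methoxylation of an ortho-bromophenol (the 5-bromovanillin to syringaldehyde reaction type), which benzyl ethers and the aryl ketone tolerate.

**Step 3**
Reactants: 4 2-hydroxy-4,5-dimethoxybenzaldehyde
Product: 5 2-(benzyloxy)-4,5-dimethoxybenzaldehyde
Conditions: BnBr (1.2 equiv), K2CO3 (1.5 equiv), DMF, 60 °C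
Reagents that add atoms: benzyl bromide, BrCc1ccccc1
Why: Williamson ether synthesis on the phenoxide masks the ring B hydroxyl so it cannot take part in the later cyclisation, and it comes off with the other benzyl groups at the end.

**Step 4**
Reactants: 3 1-[4,6-bis(benzyloxy)-2-hydroxy-3-methoxyphenyl]ethan-1-one; 5 2-(benzyloxy)-4,5-dimethoxybenzaldehyde
Product: 6 (E)-1-[4,6-bis(benzyloxy)-2-hydroxy-3-methoxyphenyl]-3-[2-(benzyloxy)-4,5-dimethoxyphenyl]prop-2-en-1-one
Conditions: KOH (50% aq., 10 equiv), EtOH/THF, rt, 48 h; then cold dil. HCl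
Reagents that add atoms: none
Why: Claisen–Schmidt crossed aldol condensation with a non-enolisable aldehyde, where E1cB dehydration gives the conjugated E-enone under thermodynamic control (the alkene geometry is lost in the next step).

**Step 5**
Reactants: 6 (E)-1-[4,6-bis(benzyloxy)-2-hydroxy-3-methoxyphenyl]-3-[2-(benzyloxy)-4,5-dimethoxyphenyl]prop-2-en-1-one
Product: 8 5,7-bis(benzyloxy)-2-[2-(benzyloxy)-4,5-dimethoxyphenyl]-8-methoxy-4H-chromen-4-one, via racemic flavanone 7 (not isolated)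
Conditions: I2 (0.1 equiv), DMSO, 130 °C, 3 h; then aq. Na2S2O3
Reagents that add atoms: none
Why: I2/DMSO oxidative cyclisation: oxa-Michael closure by the only free ortho-OH gives the flavanone, α-iodination and loss of HI give the flavone while DMSO reoxidises HI, and the transient stereocentre at C2 is erased.

**Step 6**
Reactants: 8 5,7-bis(benzyloxy)-2-[2-(benzyloxy)-4,5-dimethoxyphenyl]-8-methoxy-4H-chromen-4-one
Product: 9 5,7-dihydroxy-2-(2-hydroxy-4,5-dimethoxyphenyl)-8-methoxy-4H-chromen-4-one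
Conditions: H2 (1 atm), 10% Pd/C, THF/MeOH 1:1, rt
Reagents that add atoms: none
Why: Catalytic hydrogenolysis cleaves the three benzyl aryl ethers at once, while the methyl ethers and the chromone C2=C3 bond are inert at 1 atm and rt.

**Compound list**
1 | 1-[2,4-bis(benzyloxy)-6-hydroxyphenyl]ethan-1-one | CC(=O)c1c(O)cc(OCc2ccccc2)cc1OCc1ccccc1 | starting material
2 | 1-[4,6-bis(benzyloxy)-3-bromo-2-hydroxyphenyl]ethan-1-one | CC(=O)c1c(O)c(Br)c(OCc2ccccc2)cc1OCc1ccccc1 | intermediate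
3 | 1-[4,6-bis(benzyloxy)-2-hydroxy-3-methoxyphenyl]ethan-1-one | CC(=O)c1c(O)c(OC)c(OCc2ccccc2)cc1OCc1ccccc1 | intermediate
4 | 2-hydroxy-4,5-dimethoxybenzaldehyde | COc1cc(O)c(C=O)cc1OC | starting material
5 | 2-(benzyloxy)-4,5-dimethoxybenzaldehyde | COc1cc(OCc2ccccc2)c(C=O)cc1OC | intermediate
6 | (E)-1-[4,6-bis(benzyloxy)-2-hydroxy-3-methoxyphenyl]-3-[2-(benzyloxy)-4,5-dimethoxyphenyl]prop-2-en-1-one | COc1cc(OCc2ccccc2)c(/C=C/C(=O)c2c(O)c(OC)c(OCc3ccccc3)cc2OCc2ccccc2)cc1OC | intermediate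
7 | racemic 5,7-bis(benzyloxy)-2-[2-(benzyloxy)-4,5-dimethoxyphenyl]-8-methoxychroman-4-one (not isolated) | COc1cc(OCc2ccccc2)c(C2CC(=O)c3c(OCc4ccccc4)cc(OCc4ccccc4)c(OC)c3O2)cc1OC | intermediate
8 | 5,7-bis(benzyloxy)-2-[2-(benzyloxy)-4,5-dimethoxyphenyl]-8-methoxy-4H-chromen-4-one | COc1cc(OCc2ccccc2)c(-c2cc(=O)c3c(OCc4ccccc4)cc(OCc4ccccc4)c(OC)c3o2)cc1OC | intermediate
9 | 5,7-dihydroxy-2-(2-hydroxy-4,5-dimethoxyphenyl)-8-methoxy-4H-chromen-4-one | COc1cc(O)c(-c2cc(=O)c3c(O)cc(O)c(OC)c3o2)cc1OC | target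

**Step count**
Total steps: 6. Longest linear sequence: 5 (steps 1, 2, 4, 5, 6; 1 → 2 → 3 → 6 → 8 → 9).

**Three steps most likely to fail, with fallbacks**

Step 1 (regiochemistry of the bromination; C5 attack or dibromination would lead to the 6-methoxy series). The position of the bromine in 2 should be confirmed by NOE from the remaining aromatic H to both OCH2Ph groups. Fallback: introduce the 8-oxygen after ring C exists, where Elbs persulfate oxidation can only go para to the free 5-OH. This sets out from 1 and 5 and comes back to the route at 9. Claisen–Schmidt condensation of 1 with 5 (KOH, EtOH/THF, rt) gives (E)-1-[2,4-bis(benzyloxy)-6-hydroxyphenyl]-3-[2-(benzyloxy)-4,5-dimethoxyphenyl]prop-2-en-1-one F1. Catalytic I2 in DMSO at 130 °C takes it through racemic 5,7-bis(benzyloxy)-2-[2-(benzyloxy)-4,5-dimethoxyphenyl]chroman-4-one F2, which is not isolated, to 5,7-bis(benzyloxy)-2-[2-(benzyloxy)-4,5-dimethoxyphenyl]-4H-chromen-4-one F3. MgBr2·OEt2 in toluene/Et2O at 80 °C cleaves only the benzyl ether peri to the carbonyl (chelation) and gives 7-(benzyloxy)-2-[2-(benzyloxy)-4,5-dimethoxyphenyl]-5-hydroxy-4H-chromen-4-one F4. K2S2O8 in aqueous KOH/pyridine at 0–20 °C gives potassium 7-(benzyloxy)-2-[2-(benzyloxy)-4,5-dimethoxyphenyl]-5-hydroxy-4-oxo-4H-chromen-8-yl sulfate F5, not isolated, which dilute HCl at 80 °C hydrolyses to 7-(benzyloxy)-2-[2-(benzyloxy)-4,5-dimethoxyphenyl]-5,8-dihydroxy-4H-chromen-4-one F6. Me2SO4 (1.05 equiv) with K2CO3 in refluxing acetone methylates only the non-chelated 8-OH and gives 7-(benzyloxy)-2-[2-(benzyloxy)-4,5-dimethoxyphenyl]-5-hydroxy-8-methoxy-4H-chromen-4-one F7. Hydrogenolysis (H2, 10% Pd/C, THF/MeOH) then gives 9.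

Step 2 (hindered, electron-rich bromide; hydrodebromination back to 1 and slow exchange are the likely problems). Fallback: replace C–O coupling with methoxide by hydroxylation followed by selective O-methylation. This sets out from 2 and comes back at 3. Pd-catalysed hydroxylation of 2 (Pd2(dba)3, tBuXPhos, KOH, dioxane/H2O, 100 °C, then acid) gives 1-[4,6-bis(benzyloxy)-2,3-dihydroxyphenyl]ethan-1-one F8. MeI (1.0 equiv) with K2CO3 in acetone at rt then methylates the free 3-OH and leaves the chelated 2-OH, giving 3.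

Step 5 (HI formed in the flask may cleave benzyl ethers, iodine may iodinate the electron-rich rings, or the reaction may stall at flavanone 7). Fallback: build ring C without an oxidant by the Baker–Venkataraman route. This sets out from 3 and 5, bypasses 6, and comes back at 8. Pinnick oxidation of 5 (NaClO2, NaH2PO4, 2-methyl-2-butene, tBuOH/H2O) gives 2-(benzyloxy)-4,5-dimethoxybenzoic acid F9. Coupling with the phenol of 3 (EDC·HCl, DMAP, CH2Cl2) gives 2-acetyl-3,5-bis(benzyloxy)-6-methoxyphenyl 2-(benzyloxy)-4,5-dimethoxybenzoate F10. KOH in pyridine at 50 °C effects the acyl shift to 1-[4,6-bis(benzyloxy)-2-hydroxy-3-methoxyphenyl]-3-[2-(benzyloxy)-4,5-dimethoxyphenyl]propane-1,3-dione F11. Cyclodehydration with catalytic p-TsOH in refluxing toluene gives 8.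

**Further compounds**
F1 | step 1 | (E)-1-[2,4-bis(benzyloxy)-6-hydroxyphenyl]-3-[2-(benzyloxy)-4,5-dimethoxyphenyl]prop-2-en-1-one | COc1cc(OCc2ccccc2)c(/C=C/C(=O)c2c(O)cc(OCc3ccccc3)cc2OCc2ccccc2)cc1OC
F2 | step 1 | racemic 5,7-bis(benzyloxy)-2-[2-(benzyloxy)-4,5-dimethoxyphenyl]chroman-4-one | COc1cc(OCc2ccccc2)c(C2CC(=O)c3c(OCc4ccccc4)cc(OCc4ccccc4)cc3O2)cc1OC
F3 | step 1 | 5,7-bis(benzyloxy)-2-[2-(benzyloxy)-4,5-dimethoxyphenyl]-4H-chromen-4-one | COc1cc(OCc2ccccc2)c(-c2cc(=O)c3c(OCc4ccccc4)cc(OCc4ccccc4)cc3o2)cc1OC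
F4 | step 1 | 7-(benzyloxy)-2-[2-(benzyloxy)-4,5-dimethoxyphenyl]-5-hydroxy-4H-chromen-4-one | COc1cc(OCc2ccccc2)c(-c2cc(=O)c3c(O)cc(OCc4ccccc4)cc3o2)cc1OC
F5 | step 1 | potassium 7-(benzyloxy)-2-[2-(benzyloxy)-4,5-dimethoxyphenyl]-5-hydroxy-4-oxo-4H-chromen-8-yl sulfate | COc1cc(OCc2ccccc2)c(-c2cc(=O)c3c(O)cc(OCc4ccccc4)c(OS(=O)(=O)[O-])c3o2)cc1OC.[K+]
F6 | step 1 | 7-(benzyloxy)-2-[2-(benzyloxy)-4,5-dimethoxyphenyl]-5,8-dihydroxy-4H-chromen-4-one | COc1cc(OCc2ccccc2)c(-c2cc(=O)c3c(O)cc(OCc4ccccc4)c(O)c3o2)cc1OC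
F7 | step 1 | 7-(benzyloxy)-2-[2-(benzyloxy)-4,5-dimethoxyphenyl]-5-hydroxy-8-methoxy-4H-chromen-4-one | COc1cc(OCc2ccccc2)c(-c2cc(=O)c3c(O)cc(OCc4ccccc4)c(OC)c3o2)cc1OC
F8 | step 2 | 1-[4,6-bis(benzyloxy)-2,3-dihydroxyphenyl]ethan-1-one | CC(=O)c1c(O)c(O)c(OCc2ccccc2)cc1OCc1ccccc1
F9 | step 5 | 2-(benzyloxy)-4,5-dimethoxybenzoic acid | COc1cc(OCc2ccccc2)c(C(=O)O)cc1OC
F10 | step 5 | 2-acetyl-3,5-bis(benzyloxy)-6-methoxyphenyl 2-(benzyloxy)-4,5-dimethoxybenzoate | COc1cc(OCc2ccccc2)c(C(=O)Oc2c(C(C)=O)c(OCc3ccccc3)cc(OCc3ccccc3)c2OC)cc1OC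
F11 | step 5 | 1-[4,6-bis(benzyloxy)-2-hydroxy-3-methoxyphenyl]-3-[2-(benzyloxy)-4,5-dimethoxyphenyl]propane-1,3-dione | COc1cc(OCc2ccccc2)c(C(=O)CC(=O)c2c(O)c(OC)c(OCc3ccccc3)cc2OCc2ccccc2)cc1OC
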